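**Retrosynthetic overview**
- The ten-membered carbocycle is closed last, by ring-closing metathesis at C1=C10 of a seco-diene carrying a terminal vinyl group (C1) and an isopropenyl carbinol (C9/C10).
- The C11 methyl comes from 1,4-reduction of an α-methylene-γ-lactone with kinetic protonation.
- The cis-lactone (C6–O and C6–C7) comes from a catalytic asymmetric 2-(alkoxycarbonyl)allylation of a C1–C6 enal with a (Z)-2-(bromomethyl)enoate (C7–C10 plus C11–C13), followed by lactonisation.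
- The enal comes from Brown allylation (sets C3) and esterification with (R)-2-methylbutanoic acid; the bromide comes from a Nagao acetate aldol on methacrolein (sets C9), then Morita–Baylis–Hillman reaction and SN2′ bromination.
- Ring order: γ-lactone first, ten-membered ring second.

Assumption: germacrane numbering is used for positions (alkenes C1=C10 and C4=C5, ester at C3, hydroxyl at C9, lactone C12(=O)–O–C6, methyl on C11); in step 10 the enantiomer of the ligand is chosen to direct Re-face attack on the aldehyde, and the sense is checked in a test run.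

**Step 1**
Reactants: 1 2,2-dimethoxyacetaldehyde; 2 2-(triphenylphosphoranylidene)propanal
Product: 3 (2E)-4,4-dimethoxy-2-methylbut-2-enal
Conditions: toluene, 80 °C
Reagents that add atoms: none
Why: Wittig olefination with a stabilised ylide gives the E-enal, and the conjugated product is too unreactive to be olefinated a second time.

**Step 2**
Reactants: 3 (2E)-4,4-dimethoxy-2-methylbut-2-enal
Product: 5 (4S,5E)-7,7-dimethoxy-5-methylhepta-1,5-dien-4-ol, via diisopinocampheylborinate 4 (not isolated)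
Conditions: (−)-Ipc2B(allyl), Et2O, −78 °C; then NaOH, H2O2, 0 °C to rt
Reagents that add atoms: (−)-B-allyldiisopinocampheylborane, C=CCB([C@@H]1C[C@@H]2C[C@H]([C@H]1C)C2(C)C)[C@@H]1C[C@@H]2C[C@H]([C@H]1C)C2(C)C
Why: Brown asymmetric allylboration through a closed chair transition state; the reagent derived from (+)-α-pinene adds allyl to the Si face of the aldehyde and sets C3 as S.

**Step 3**
Reactants: 5 (4S,5E)-7,7-dimethoxy-5-methylhepta-1,5-dien-4-ol; 6 (2R)-2-methylbutanoic acid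
Product: 7 (4S,5E)-7,7-dimethoxy-5-methylhepta-1,5-dien-4-yl (2R)-2-methylbutanoate
Conditions: DCC, DMAP (cat.), CH2Cl2, 0 °C to rt
Reagents that add atoms: none
Why: Steglich esterification acylates the secondary allylic alcohol without touching the carbinol centre or the α-centre of the acid.

**Step 4**
Reactants: 7 (4S,5E)-7,7-dimethoxy-5-methylhepta-1,5-dien-4-yl (2R)-2-methylbutanoate
Product: 8 (2E,4S)-3-methyl-1-oxohepta-2,6-dien-4-yl (2R)-2-methylbutanoate
Conditions: TsOH·H2O (cat.), acetone/H2O, rt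
Reagents that add atoms: water, O
Why: Acid-catalysed acetal hydrolysis unmasks the conjugated E-enal while the allylic ester survives the mild conditions.

**Step 5**
Reactants: 9 1-[(4R)-4-benzyl-2-sulfanylidene-1,3-thiazolidin-3-yl]ethan-1-one; 10 2-methylprop-2-enal (methacrolein)
Product: 11 (3S)-1-[(4R)-4-benzyl-2-sulfanylidene-1,3-thiazolidin-3-yl]-3-hydroxy-4-methylpent-4-en-1-one
Conditions: Sn(OTf)2, N-ethylpiperidine, CH2Cl2, −50 °C; then 10, −78 °C
Reagents that add atoms: none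
Why: Nagao acetate aldol addition; the tin enolate chelated by the thiocarbonyl reacts through a chair transition state on the face opposite the benzyl group, giving the 3S carbinol (future C9).

**Step 6**
Reactants: 11 (3S)-1-[(4R)-4-benzyl-2-sulfanylidene-1,3-thiazolidin-3-yl]-3-hydroxy-4-methylpent-4-en-1-one
Product: 12 (3S)-1-[(4R)-4-benzyl-2-sulfanylidene-1,3-thiazolidin-3-yl]-3-[(tert-butyldimethylsilyl)oxy]-4-methylpent-4-en-1-one
Conditions: TBSOTf, 2,6-lutidine, CH2Cl2, −78 to 0 °C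
Reagents that add atoms: TBSOTf, CC(C)(C)[Si](C)(C)OS(=O)(=O)C(F)(F)F
Why: Silylation with a silyl triflate protects the C9 hydroxyl for the amine, bromination and chromium steps that follow.

**Step 7**
Reactants: 12 (3S)-1-[(4R)-4-benzyl-2-sulfanylidene-1,3-thiazolidin-3-yl]-3-[(tert-butyldimethylsilyl)oxy]-4-methylpent-4-en-1-one
Product: 13 (3S)-3-[(tert-butyldimethylsilyl)oxy]-4-methylpent-4-enal
Conditions: i-Bu2AlH, CH2Cl2, −78 °C; aq. potassium sodium tartrate work-up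
Reagents that add atoms: none
Why: Hydride reduction of the activated N-acylthiazolidinethione stops at the aldehyde through a stable tetrahedral aluminate and releases the auxiliary.

**Step 8**
Reactants: 13 (3S)-3-[(tert-butyldimethylsilyl)oxy]-4-methylpent-4-enal; 14 methyl acrylate
Product: 15 methyl (5S)-5-[(tert-butyldimethylsilyl)oxy]-3-hydroxy-6-methyl-2-methylidenehept-6-enoate (both C3 epimers)
Conditions: DABCO (1 equiv), 14 (neat, excess), rt, 5 d
Reagents that add atoms: none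
Why: Morita–Baylis–Hillman reaction attaches the acrylate unit at C7; the new carbinol centre is irrelevant because it is removed in step 9.

**Step 9**
Reactants: 15 methyl (5S)-5-[(tert-butyldimethylsilyl)oxy]-3-hydroxy-6-methyl-2-methylidenehept-6-enoate
Product: 16 methyl (2Z,5S)-2-(bromomethyl)-5-[(tert-butyldimethylsilyl)oxy]-6-methylhepta-2,6-dienoate
Conditions: NBS, Me2S, CH2Cl2, 0 °C to rt
Reagents that add atoms: NBS, BrN1C(=O)CCC1=O
Why: SN2′ bromination of the Baylis–Hillman alcohol (Corey–Kim-type activation) gives the thermodynamically preferred (Z)-2-(bromomethyl)enoate.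

**Step 10**
Reactants: 8 (2E,4S)-3-methyl-1-oxohepta-2,6-dien-4-yl (2R)-2-methylbutanoate; 16 methyl (2Z,5S)-2-(bromomethyl)-5-[(tert-butyldimethylsilyl)oxy]-6-methylhepta-2,6-dienoate
Product: 19 (1E,3S)-1-[(2S,3S)-3-{(2S)-2-[(tert-butyldimethylsilyl)oxy]-3-methylbut-3-en-1-yl}-4-methylidene-5-oxooxolan-2-yl]-2-methylhexa-1,5-dien-3-yl (2R)-2-methylbutanoate, via trimethylsilyl ether 17 (not isolated), via hydroxy ester 18 (not isolated)
Conditions: CrCl2 (10 mol %), the appropriate enantiomer of C2-symmetric 1,8-bis(4-isopropyl-4,5-dihydrooxazol-2-yl)-3,6-diphenyl-9H-carbazole (12 mol %), Mn powder, TMSCl, i-Pr2NEt, THF, rt; then 1 M HCl, THF, 0 °C; then PPTS (cat.), CH2Cl2, rt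
Reagents that add atoms: TMSCl, C[Si](C)(C)Cl (silyl group of 17 only)
Why: Catalytic asymmetric Nozaki–Hiyama 2-(alkoxycarbonyl)allylation; the (Z)-bromide gives an allylchromium that reacts through a chair transition state with the C8 chain cis to CH2Cr, so C6 and C7 form syn (cis-lactone after acid lactonisation), and the chiral ligand directs attack to the Re face of the enal (6S,7S here, which is 6R,7S in the target once C11 is saturated).

**Step 11**
Reactants: 19 the α-methylene lactone from step 10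
Product: 20 (1E,3S)-1-[(2R,3S,4R)-3-{(2S)-2-[(tert-butyldimethylsilyl)oxy]-3-methylbut-3-en-1-yl}-4-methyl-5-oxooxolan-2-yl]-2-methylhexa-1,5-dien-3-yl (2R)-2-methylbutanoate
Conditions: Cu(OAc)2·H2O (5 mol %), 1,2-bis(diphenylphosphino)benzene (5 mol %), (EtO)2MeSiH, t-BuOH, toluene, 0 °C to rt
Reagents that add atoms: none
Why: Copper hydride 1,4-reduction touches only the α-methylene lactone, and the enolate is protonated by t-BuOH on the face opposite the cis C6 and C7 substituents, giving 11R.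

**Step 12**
Reactants: 20 the silyl-protected α-methyl lactone from step 11
Product: 21 (1E,3S)-1-[(2R,3S,4R)-3-[(2S)-2-hydroxy-3-methylbut-3-en-1-yl]-4-methyl-5-oxooxolan-2-yl]-2-methylhexa-1,5-dien-3-yl (2R)-2-methylbutanoate
Conditions: HF·pyridine, pyridine, THF, 0 °C to rt
Reagents that add atoms: none
Why: Fluoride desilylation frees the C9 hydroxyl; ester, lactone and alkenes are inert to buffered HF.

**Step 13**
Reactants: 21 the seco-diene from step 12
Product: 22 (1(10)Z,4E)-(3S,6R,7S,9S,11R)-9-hydroxy-3-{[(2R)-2-methylbutanoyl]oxy}germacra-1(10),4-dien-12,6-olide (CNP0276536.2)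
Conditions: second-generation Grubbs catalyst (H2IMes)(PCy3)Cl2Ru=CHPh (10 mol %), 1,4-benzoquinone (20 mol %), toluene (1 mM), 80 °C
Reagents that add atoms: none
Why: Ring-closing metathesis of the terminal vinyl group with the hydroxyl-bearing isopropenyl group forms the trisubstituted C1=C10 alkene, Z being favoured because an E-alkene costs about 3 kcal/mol more strain in a ten-membered ring.

**Compound list**
1 | 2,2-dimethoxyacetaldehyde | COC(OC)C=O | starting material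
2 | 2-(triphenylphosphoranylidene)propanal | CC(C=O)=P(c1ccccc1)(c1ccccc1)c1ccccc1 | starting material
3 | (2E)-4,4-dimethoxy-2-methylbut-2-enal | COC(OC)/C=C(\C)C=O | intermediate
4 | (4S,5E)-7,7-dimethoxy-5-methylhepta-1,5-dien-4-yl diisopinocampheylborinate | C=CC[C@H](OB([C@@H]1C[C@@H]2C[C@H]([C@H]1C)C2(C)C)[C@@H]1C[C@@H]2C[C@H]([C@H]1C)C2(C)C)/C(C)=C/C(OC)OC | intermediate
5 | (4S,5E)-7,7-dimethoxy-5-methylhepta-1,5-dien-4-ol | C=CC[C@H](O)/C(C)=C/C(OC)OC | intermediate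
6 | (2R)-2-methylbutanoic acid | CC[C@@H](C)C(=O)O | starting material
7 | (4S,5E)-7,7-dimethoxy-5-methylhepta-1,5-dien-4-yl (2R)-2-methylbutanoate | CC[C@@H](C)C(=O)O[C@@H](CC=C)/C(C)=C/C(OC)OC | intermediate
8 | (2E,4S)-3-methyl-1-oxohepta-2,6-dien-4-yl (2R)-2-methylbutanoate | CC[C@@H](C)C(=O)O[C@@H](CC=C)/C(C)=C/C=O | intermediate
9 | 1-[(4R)-4-benzyl-2-sulfanylidene-1,3-thiazolidin-3-yl]ethan-1-one | CC(=O)N1C(=S)SC[C@H]1Cc1ccccc1 | starting material
10 | 2-methylprop-2-enal (methacrolein) | CC(=C)C=O | starting material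
11 | (3S)-1-[(4R)-4-benzyl-2-sulfanylidene-1,3-thiazolidin-3-yl]-3-hydroxy-4-methylpent-4-en-1-one | CC(=C)[C@@H](O)CC(=O)N1C(=S)SC[C@H]1Cc1ccccc1 | intermediate
12 | (3S)-1-[(4R)-4-benzyl-2-sulfanylidene-1,3-thiazolidin-3-yl]-3-[(tert-butyldimethylsilyl)oxy]-4-methylpent-4-en-1-one | CC(=C)[C@@H](O[Si](C)(C)C(C)(C)C)CC(=O)N1C(=S)SC[C@H]1Cc1ccccc1 | intermediate
13 | (3S)-3-[(tert-butyldimethylsilyl)oxy]-4-methylpent-4-enal | CC(=C)[C@@H](O[Si](C)(C)C(C)(C)C)CC=O | intermediate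
14 | methyl acrylate | C=CC(=O)OC | starting material
15 | methyl (5S)-5-[(tert-butyldimethylsilyl)oxy]-3-hydroxy-6-methyl-2-methylidenehept-6-enoate (both C3 epimers) | CC(=C)[C@@H](O[Si](C)(C)C(C)(C)C)CC(O)C(=C)C(=O)OC | intermediate
16 | methyl (2Z,5S)-2-(bromomethyl)-5-[(tert-butyldimethylsilyl)oxy]-6-methylhepta-2,6-dienoate | CC(=C)[C@@H](O[Si](C)(C)C(C)(C)C)C/C=C(\CBr)C(=O)OC | intermediate
17 | methyl (3S,4S,5E,7S)-3-{(2S)-2-[(tert-butyldimethylsilyl)oxy]-3-methylbut-3-en-1-yl}-6-methyl-7-{[(2R)-2-methylbutanoyl]oxy}-2-methylidene-4-[(trimethylsilyl)oxy]deca-5,9-dienoate | CC[C@@H](C)C(=O)O[C@@H](CC=C)/C(C)=C/[C@H](O[Si](C)(C)C)[C@@H](C[C@H](O[Si](C)(C)C(C)(C)C)C(C)=C)C(=C)C(=O)OC | intermediate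
18 | methyl (3S,4S,5E,7S)-3-{(2S)-2-[(tert-butyldimethylsilyl)oxy]-3-methylbut-3-en-1-yl}-4-hydroxy-6-methyl-7-{[(2R)-2-methylbutanoyl]oxy}-2-methylidenedeca-5,9-dienoate | CC[C@@H](C)C(=O)O[C@@H](CC=C)/C(C)=C/[C@H](O)[C@@H](C[C@H](O[Si](C)(C)C(C)(C)C)C(C)=C)C(=C)C(=O)OC | intermediate
19 | (1E,3S)-1-[(2S,3S)-3-{(2S)-2-[(tert-butyldimethylsilyl)oxy]-3-methylbut-3-en-1-yl}-4-methylidene-5-oxooxolan-2-yl]-2-methylhexa-1,5-dien-3-yl (2R)-2-methylbutanoate | CC[C@@H](C)C(=O)O[C@@H](CC=C)/C(C)=C/[C@@H]1OC(=O)C(=C)[C@@H]1C[C@H](O[Si](C)(C)C(C)(C)C)C(C)=C | intermediate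
20 | (1E,3S)-1-[(2R,3S,4R)-3-{(2S)-2-[(tert-butyldimethylsilyl)oxy]-3-methylbut-3-en-1-yl}-4-methyl-5-oxooxolan-2-yl]-2-methylhexa-1,5-dien-3-yl (2R)-2-methylbutanoate | CC[C@@H](C)C(=O)O[C@@H](CC=C)/C(C)=C/[C@@H]1OC(=O)[C@H](C)[C@@H]1C[C@H](O[Si](C)(C)C(C)(C)C)C(C)=C | intermediate
21 | (1E,3S)-1-[(2R,3S,4R)-3-[(2S)-2-hydroxy-3-methylbut-3-en-1-yl]-4-methyl-5-oxooxolan-2-yl]-2-methylhexa-1,5-dien-3-yl (2R)-2-methylbutanoate | CC[C@@H](C)C(=O)O[C@@H](CC=C)/C(C)=C/[C@@H]1OC(=O)[C@H](C)[C@@H]1C[C@H](O)C(C)=C | intermediate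
22 | (1(10)Z,4E)-(3S,6R,7S,9S,11R)-9-hydroxy-3-{[(2R)-2-methylbutanoyl]oxy}germacra-1(10),4-dien-12,6-olide | CC[C@@H](C)C(=O)O[C@H]1C/C=C(/C)[C@@H](O)C[C@@H]2[C@H](/C=C/1C)OC(=O)[C@@H]2C | target

**Totals**
Total step count: 13. Longest linear sequence: 9 steps (steps 5 to 9, then 10 to 13).

**Three steps most likely to fail**

Step 13 (ring-closing metathesis). The ring is strained, one partner is a hindered 1,1-disubstituted alkene, and the Z geometry rests on ring strain alone. Fallback: a Nozaki–Hiyama–Kishi macrocyclisation at C9–C10 with the Z geometry fixed beforehand in a vinyl iodide. It sets out from compound 3 (reusing 9, 6 and 14) and comes back to the route at compound 22.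

The west half is rebuilt as follows. Compound 3 and 9 under the step 5 conditions give the aldol adduct (3S,4E)-1-[(4R)-4-benzyl-2-sulfanylidene-1,3-thiazolidin-3-yl]-3-hydroxy-6,6-dimethoxy-4-methylhex-4-en-1-one F6. TBSOTf and 2,6-lutidine give its silyl ether F7. i-Bu2AlH gives the aldehyde (3S,4E)-3-[(tert-butyldimethylsilyl)oxy]-6,6-dimethoxy-4-methylhex-4-enal F8. A Stork–Zhao-type Wittig reaction with Ph3P=C(I)CH3 (from EtPPh3I, n-BuLi, I2, then NaN(SiMe3)2; THF, −78 °C) gives the vinyl iodide (2E,4S,6Z)-4-[(tert-butyldimethylsilyl)oxy]-7-iodo-1,1-dimethoxy-3-methylocta-2,6-diene F9. Bu4NF gives the alcohol (2E,4S,6Z)-7-iodo-1,1-dimethoxy-3-methylocta-2,6-dien-4-ol F10. Acid 6 with DCC and DMAP gives the ester (2E,4S,6Z)-7-iodo-1,1-dimethoxy-3-methylocta-2,6-dien-4-yl (2R)-2-methylbutanoate F11. TsOH in aqueous acetone gives the enal (2E,4S,6Z)-7-iodo-3-methyl-1-oxoocta-2,6-dien-4-yl (2R)-2-methylbutanoate F12.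

The east half starts from commercial 3-[(tert-butyldimethylsilyl)oxy]propanal. With 14 and DABCO it gives methyl 5-[(tert-butyldimethylsilyl)oxy]-3-hydroxy-2-methylidenepentanoate F13, and NBS/Me2S gives methyl (2Z)-2-(bromomethyl)-5-[(tert-butyldimethylsilyl)oxy]pent-2-enoate F14.

F12 and F14 under the step 10 conditions (no nickel, so the vinyl iodide is untouched) give the trimethylsilyl ether F15, then the hydroxy ester methyl (3S,4S,5E,7S,9Z)-3-{2-[(tert-butyldimethylsilyl)oxy]ethyl}-4-hydroxy-10-iodo-6-methyl-7-{[(2R)-2-methylbutanoyl]oxy}-2-methylideneundeca-5,9-dienoate F16, then the lactone (1E,3S,5Z)-1-[(2S,3S)-3-{2-[(tert-butyldimethylsilyl)oxy]ethyl}-4-methylidene-5-oxooxolan-2-yl]-6-iodo-2-methylhepta-1,5-dien-3-yl (2R)-2-methylbutanoate F17. The step 11 conditions give the α-methyl lactone F18. HF·pyridine gives the primary alcohol F19, and Dess–Martin periodinane gives the aldehyde F20. Ring closure with CrCl2 and NiCl2 (1 mol %) in DMSO/THF at 2 mM gives 22; the C9 carbinol is then set by the macrocycle, and a wrong epimer would be corrected by oxidation and reduction.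

Step 10 (catalytic asymmetric chromium allylation). The γ-substituted, ester-bearing allyl bromide is beyond the best-documented scope, so the syn ratio or the facial control may fall short; because both partners are single enantiomers, any wrong-face product is a separable diastereomer. Fallback: an organocatalysed allylboration through a closed boron transition state. It sets out from compound 15 and comes back at compound 18. Ac2O, pyridine and DMAP give the acetate methyl (5S)-3-acetoxy-5-[(tert-butyldimethylsilyl)oxy]-6-methyl-2-methylidenehept-6-enoate F1. SN2′ borylation with B2pin2, CuCl (cat.) and KOAc in DMF gives the allylboronate methyl (2E,5S)-5-[(tert-butyldimethylsilyl)oxy]-6-methyl-2-[(4,4,5,5-tetramethyl-1,3,2-dioxaborolan-2-yl)methyl]hepta-2,6-dienoate F2, in which the chain is cis to CH2B. F2 and 8 with (R)-TRIP phosphoric acid (10 mol %, the antipode expected to direct Re-face attack) in toluene give the pinacol borate ester F3, which is hydrolysed on work-up to 18 and lactonised to 19 as in step 10.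

Step 11 (C11 configuration by kinetic protonation). The methyl ends up cis to the C7 substituent, which is the less stable epimer, so selectivity could be modest or erode. Fallback: carry the α-methylene lactone through and set C11 last by face-selective hydrogenation. It sets out from compound 19 and comes back at compound 22. HF·pyridine gives the alcohol (1E,3S)-1-[(2S,3S)-3-[(2S)-2-hydroxy-3-methylbut-3-en-1-yl]-4-methylidene-5-oxooxolan-2-yl]-2-methylhexa-1,5-dien-3-yl (2R)-2-methylbutanoate F4. Ring-closing metathesis under the step 13 conditions gives the macrocyclic α-methylene lactone (1(10)Z,4E)-(3S,6S,7S,9S)-9-hydroxy-3-{[(2R)-2-methylbutanoyl]oxy}germacra-1(10),4,11(13)-trien-12,6-olide F5. H2 (1 atm) with RhCl(PPh3)3 in benzene reduces only the exocyclic alkene, from the lactone face opposite the ring carbons, to give 22.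

**Further compounds**
F1 | step 10 | methyl (5S)-3-acetoxy-5-[(tert-butyldimethylsilyl)oxy]-6-methyl-2-methylidenehept-6-enoate (both C3 epimers) | CC(=C)[C@@H](O[Si](C)(C)C(C)(C)C)CC(OC(C)=O)C(=C)C(=O)OC
F2 | step 10 | methyl (2E,5S)-5-[(tert-butyldimethylsilyl)oxy]-6-methyl-2-[(4,4,5,5-tetramethyl-1,3,2-dioxaborolan-2-yl)methyl]hepta-2,6-dienoate | CC(=C)[C@@H](O[Si](C)(C)C(C)(C)C)C/C=C(\CB1OC(C)(C)C(C)(C)O1)C(=O)OC
F3 | step 10 | pinacol borate ester of 18 (boron on the C4 oxygen) | CC[C@@H](C)C(=O)O[C@@H](CC=C)/C(C)=C/[C@H](OB1OC(C)(C)C(C)(C)O1)[C@@H](C[C@H](O[Si](C)(C)C(C)(C)C)C(C)=C)C(=C)C(=O)OC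
F4 | step 11 | (1E,3S)-1-[(2S,3S)-3-[(2S)-2-hydroxy-3-methylbut-3-en-1-yl]-4-methylidene-5-oxooxolan-2-yl]-2-methylhexa-1,5-dien-3-yl (2R)-2-methylbutanoate | CC[C@@H](C)C(=O)O[C@@H](CC=C)/C(C)=C/[C@@H]1OC(=O)C(=C)[C@@H]1C[C@H](O)C(C)=C
F5 | step 11 | (1(10)Z,4E)-(3S,6S,7S,9S)-9-hydroxy-3-{[(2R)-2-methylbutanoyl]oxy}germacra-1(10),4,11(13)-trien-12,6-olide | CC[C@@H](C)C(=O)O[C@H]1C/C=C(/C)[C@@H](O)C[C@@H]2[C@H](/C=C/1C)OC(=O)C2=C
F6 | step 13 | (3S,4E)-1-[(4R)-4-benzyl-2-sulfanylidene-1,3-thiazolidin-3-yl]-3-hydroxy-6,6-dimethoxy-4-methylhex-4-en-1-one | COC(OC)/C=C(C)/[C@@H](O)CC(=O)N1C(=S)SC[C@H]1Cc1ccccc1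
F7 | step 13 | (3S,4E)-1-[(4R)-4-benzyl-2-sulfanylidene-1,3-thiazolidin-3-yl]-3-[(tert-butyldimethylsilyl)oxy]-6,6-dimethoxy-4-methylhex-4-en-1-one | COC(OC)/C=C(C)/[C@@H](O[Si](C)(C)C(C)(C)C)CC(=O)N1C(=S)SC[C@H]1Cc1ccccc1
F8 | step 13 | (3S,4E)-3-[(tert-butyldimethylsilyl)oxy]-6,6-dimethoxy-4-methylhex-4-enal | COC(OC)/C=C(C)/[C@@H](O[Si](C)(C)C(C)(C)C)CC=O
F9 | step 13 | (2E,4S,6Z)-4-[(tert-butyldimethylsilyl)oxy]-7-iodo-1,1-dimethoxy-3-methylocta-2,6-diene | COC(OC)/C=C(C)/[C@@H](O[Si](C)(C)C(C)(C)C)C/C=C(/C)I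
F10 | step 13 | (2E,4S,6Z)-7-iodo-1,1-dimethoxy-3-methylocta-2,6-dien-4-ol | COC(OC)/C=C(C)/[C@@H](O)C/C=C(/C)I
F11 | step 13 | (2E,4S,6Z)-7-iodo-1,1-dimethoxy-3-methylocta-2,6-dien-4-yl (2R)-2-methylbutanoate | CC[C@@H](C)C(=O)O[C@@H](C/C=C(/C)I)/C(C)=C/C(OC)OC
F12 | step 13 | (2E,4S,6Z)-7-iodo-3-methyl-1-oxoocta-2,6-dien-4-yl (2R)-2-methylbutanoate | CC[C@@H](C)C(=O)O[C@@H](C/C=C(/C)I)/C(C)=C/C=O
F13 | step 13 | methyl 5-[(tert-butyldimethylsilyl)oxy]-3-hydroxy-2-methylidenepentanoate (racemic) | CC(C)(C)[Si](C)(C)OCCC(O)C(=C)C(=O)OC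
F14 | step 13 | methyl (2Z)-2-(bromomethyl)-5-[(tert-butyldimethylsilyl)oxy]pent-2-enoate | CC(C)(C)[Si](C)(C)OCC/C=C(\CBr)C(=O)OC
F15 | step 13 | methyl (3S,4S,5E,7S,9Z)-3-{2-[(tert-butyldimethylsilyl)oxy]ethyl}-10-iodo-6-methyl-7-{[(2R)-2-methylbutanoyl]oxy}-2-methylidene-4-[(trimethylsilyl)oxy]undeca-5,9-dienoate | CC[C@@H](C)C(=O)O[C@@H](C/C=C(/C)I)/C(C)=C/[C@H](O[Si](C)(C)C)[C@@H](CCO[Si](C)(C)C(C)(C)C)C(=C)C(=O)OC
F16 | step 13 | methyl (3S,4S,5E,7S,9Z)-3-{2-[(tert-butyldimethylsilyl)oxy]ethyl}-4-hydroxy-10-iodo-6-methyl-7-{[(2R)-2-methylbutanoyl]oxy}-2-methylideneundeca-5,9-dienoate | CC[C@@H](C)C(=O)O[C@@H](C/C=C(/C)I)/C(C)=C/[C@H](O)[C@@H](CCO[Si](C)(C)C(C)(C)C)C(=C)C(=O)OC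
F17 | step 13 | (1E,3S,5Z)-1-[(2S,3S)-3-{2-[(tert-butyldimethylsilyl)oxy]ethyl}-4-methylidene-5-oxooxolan-2-yl]-6-iodo-2-methylhepta-1,5-dien-3-yl (2R)-2-methylbutanoate | CC[C@@H](C)C(=O)O[C@@H](C/C=C(/C)I)/C(C)=C/[C@@H]1OC(=O)C(=C)[C@@H]1CCO[Si](C)(C)C(C)(C)C
F18 | step 13 | (1E,3S,5Z)-1-[(2R,3S,4R)-3-{2-[(tert-butyldimethylsilyl)oxy]ethyl}-4-methyl-5-oxooxolan-2-yl]-6-iodo-2-methylhepta-1,5-dien-3-yl (2R)-2-methylbutanoate | CC[C@@H](C)C(=O)O[C@@H](C/C=C(/C)I)/C(C)=C/[C@@H]1OC(=O)[C@H](C)[C@@H]1CCO[Si](C)(C)C(C)(C)C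
F19 | step 13 | (1E,3S,5Z)-1-[(2R,3S,4R)-3-(2-hydroxyethyl)-4-methyl-5-oxooxolan-2-yl]-6-iodo-2-methylhepta-1,5-dien-3-yl (2R)-2-methylbutanoate | CC[C@@H](C)C(=O)O[C@@H](C/C=C(/C)I)/C(C)=C/[C@@H]1OC(=O)[C@H](C)[C@@H]1CCO
F20 | step 13 | (1E,3S,5Z)-6-iodo-2-methyl-1-[(2R,3S,4R)-4-methyl-5-oxo-3-(2-oxoethyl)oxolan-2-yl]hepta-1,5-dien-3-yl (2R)-2-methylbutanoate | CC[C@@H](C)C(=O)O[C@@H](C/C=C(/C)I)/C(C)=C/[C@@H]1OC(=O)[C@H](C)[C@@H]1CC=O
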